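**Retrosynthetic overview**

1. Labels (dibenzo[b,e][1,4]dioxin numbering): ring B = C1–C4/C4a/C10a, ring D = C5a/C6–C9/C9a, dioxin oxygens O5 and O10; ring A is the aryloxy group on C4; ring E (C1'–C6') sits on O8 and is fused to ring D through the furan bond C9–C2'.
2. Key disconnection: the furan ring is opened at C9–C2'. Both carbons are C–H sites flanked by two oxygens (C9 by O8/O10, C2' by O1'/O3'), so this bond is made last by twofold C–H palladation of the open 8-aryloxy-dibenzodioxin 15; no halogen or metal handle is ever placed on rings D or E.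
3. Dioxin ring: O10–C10a and O4–C4 by SNAr (step 5) on the ring-B linchpin 9, then O5–C4a by intramolecular Ullmann coupling (step 7). The two CHO groups of 9 (the later C1–OH and C3–OH, each ortho/para to C4 and C10a) activate both C–F bonds; Br marks C4a.
4. The oxygens at C1, C3 and O5 are carried as formyl groups and revealed together by Baeyer–Villiger oxidation (step 6). CHO at the O5 site of ring D also makes the D-ring phenol (O10) unique and rules out Smiles scrambling.
5. Ring order: four separate benzene rings A, B, D, E → dioxin ring (step 7) → furan ring (step 8) → sevenfold O-demethylation (step 9).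

Key step: step 8

Remark: the target (C24H14O11) has no stereocentre and no stereogenic axis, so it is achiral and the route needs no stereocontrol.

**Route**

Step 1
Reactants: 1 4-bromo-2,6-dimethoxybenzaldehyde; 2 3,5-dimethoxyphenol
Product: 3 4-(3,5-dimethoxyphenoxy)-2,6-dimethoxybenzaldehyde
Conditions: CuI (10 mol %), N,N-dimethylglycine·HCl (30 mol %), Cs2CO3, 1,4-dioxane, 90 °C
Reagents that add atoms: none
Why: Ullmann diaryl ether synthesis with matched polarity (aryl bromide activated by the para-formyl group, electron-rich phenoxide) should give the ether, the non-enolisable aldehyde and the methyl ethers being inert to Cu(I)/carbonate.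

Step 2
Reactants: 3 4-(3,5-dimethoxyphenoxy)-2,6-dimethoxybenzaldehyde
Product: 4 4-(3,5-dimethoxyphenoxy)-2-hydroxy-6-methoxybenzaldehyde
Conditions: BCl3 (1.1 equiv), CH2Cl2, −78 → 0 °C; aqueous work-up
Reagents that add atoms: none
Why: Chelation-controlled ether cleavage, in which BCl3 bound to the formyl oxygen is delivered to one of the two equivalent ortho-methoxy groups only (the resulting six-membered aryloxyboron chelate shuts down the second cleavage), so exactly one phenol, the later O10, is set free while the E-ring methoxy groups are untouched.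

Step 3
Reactants: 5 2-bromo-1,3-difluorobenzene
Product: 6 2-bromo-1,3-difluoro-4,6-diiodobenzene
Conditions: NIS (2.3 equiv), CF3SO3H, 0 °C → rt
Reagents that add atoms: N-iodosuccinimide, O=C1CCC(=O)N1I
Why: Electrophilic aromatic iodination with acid-activated NIS, in which each fluorine directs ortho/para so that C4 and C6 (ortho to one F, para to the other) are iodinated and C5 (meta to both F) is not.

Step 4
Reactants: 6 2-bromo-1,3-difluoro-4,6-diiodobenzene
Product: 9 5-bromo-4,6-difluorobenzene-1,3-dicarbaldehyde, via mono-hemiaminalate iodide 7 (not isolated), via bis-hemiaminalate 8 (not isolated)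
Conditions: i-PrMgCl·LiCl (1.05 equiv), THF, −40 °C; DMF; i-PrMgCl·LiCl (1.1 equiv), −40 °C; DMF; then 2 M HCl, 0 °C
Reagents that add atoms: N,N-dimethylformamide, CN(C)C=O
Why: Iodine–magnesium exchange with the turbo-Grignard reagent is much faster at C–I than at C–Br, the magnesium hemiaminalate formed with DMF (Bouveault formylation) masks the first aldehyde during the second exchange, and at −40 °C the ortho-fluoro arylmagnesium species neither eliminate nor migrate, so the bromine stays between the two fluorines.

Step 5
Reactants: 4 4-(3,5-dimethoxyphenoxy)-2-hydroxy-6-methoxybenzaldehyde; 9 5-bromo-4,6-difluorobenzene-1,3-dicarbaldehyde; 2 3,5-dimethoxyphenol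
Product: 11 5-bromo-4-(3,5-dimethoxyphenoxy)-6-[5-(3,5-dimethoxyphenoxy)-2-formyl-3-methoxyphenoxy]benzene-1,3-dicarbaldehyde, via mono-aryl fluoro dialdehyde 10 (not isolated)
Conditions: 4 added slowly to 9 (1.1 equiv), K2CO3, DMF, 0 °C → rt; then 2 (1.5 equiv), K2CO3, 60 °C
Reagents that add atoms: none
Why: Nucleophilic aromatic substitution (SNAr), in which each C–F is ortho to one formyl group and para to the other whereas C–Br is meta to both and stays, the first aryloxy group lowers the electrophilicity of the ring so that the second fluoride is displaced only by the added phenoxide of 2 at higher temperature, and no Smiles rearrangement can scramble the oxygens because the D-ring carbon next to the new ether carries CHO and not OH.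

Step 6
Reactants: 11 5-bromo-4-(3,5-dimethoxyphenoxy)-6-[5-(3,5-dimethoxyphenoxy)-2-formyl-3-methoxyphenoxy]benzene-1,3-dicarbaldehyde
Product: 13 5-bromo-4-(3,5-dimethoxyphenoxy)-6-[5-(3,5-dimethoxyphenoxy)-2-hydroxy-3-methoxyphenoxy]benzene-1,3-diol, via tris-formate 12 (not isolated)
Conditions: mCPBA (4 equiv), NaHCO3, CH2Cl2, rt → 40 °C; then K2CO3 (cat.), degassed MeOH, rt; dilute HCl
Reagents that add atoms: meta-chloroperoxybenzoic acid, OOC(=O)c1cccc(Cl)c1
Why: Baeyer–Villiger oxidation (the peracid variant of the Dakin reaction), in which every formyl group sits on a carbon with oxygen substituents ortho and para so that the aryl group migrates to give aryl formates, as in the established SNAr/Baeyer–Villiger route to diaryl ether phenols, and mild methanolysis then frees the three phenols without touching C–Br or the aryl ethers.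

Step 7
Reactants: 13 5-bromo-4-(3,5-dimethoxyphenoxy)-6-[5-(3,5-dimethoxyphenoxy)-2-hydroxy-3-methoxyphenoxy]benzene-1,3-diol
Product: 15 4,8-bis(3,5-dimethoxyphenoxy)-1,3,6-trimethoxydibenzo[b,e][1,4]dioxine, via dibenzodioxin-1,3-diol 14 (not isolated)
Conditions: CuCl (20 mol %), 2,2,6,6-tetramethylheptane-3,5-dione (40 mol %), Cs2CO3 (5 equiv), degassed NMP, 120 °C; then MeI (excess), 25 °C
Reagents that add atoms: iodomethane, CI
Why: Intramolecular Ullmann etherification, in which only the D-ring phenoxide (the later O5) can reach the C–Br carbon through a six-membered transition state, the B ring is no longer activated so the ether already in place cannot migrate, and the two remaining phenoxides are capped in the same flask by Williamson methylation to protect ring B from oxidation in step 8.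

Step 8
Reactants: 15 4,8-bis(3,5-dimethoxyphenoxy)-1,3,6-trimethoxydibenzo[b,e][1,4]dioxine
Product: 16 hepta-O-methyl ether of the target (benzofuro-fused dibenzodioxin, all seven OH as OMe)
Conditions: Pd(OAc)2 (10–20 mol %), K2CO3 (10 mol %), PivOH, air or O2 (1 atm), 120 °C
Reagents that add atoms: none
Why: Pd(II) pivalate palladates the electron-rich E ring at C2' (C2' and C6' are equivalent) and then activates C9–H of ring D by concerted metalation–deprotonation through a six-membered diaryl-ether palladacycle; C–C reductive elimination forms the C9–C2' bond and Pd(0) is reoxidised by O2. The closest known reaction type is the Pd(OAc)2/PivOH/air intramolecular dehydrogenative biaryl coupling of diaryl ethers to dibenzofurans. The furan ring (O8, C8, C9, C2', C1') is closed by this five-membered-ring-forming reductive elimination, and no stereocentre is created. The step needs C9–H over C7–H selectivity on ring D: the methyl of the C6–OMe group must lie in the ring plane on the C7 side (its other side is O5) and shields C7–H, whereas C9–H is flanked by the ring-bound O10; C9 is also para to the C6–OMe donor, and closure at C7 would force two methoxy groups into the new bay region. No second furan can form because ring B has no C–H ortho to its aryloxy carbon C4 (C3 carries OMe, C4a carries O5), so the A-ring ether is a spectator.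

Step 9
Reactants: 16 hepta-O-methyl ether of the target
Product: 17 target CNP0256302.0 (fucofuroeckol-type heptaphenol)
Conditions: BBr3 (14 equiv), CH2Cl2, −78 °C → rt, argon; MeOH then H2O
Reagents that add atoms: none
Why: Lewis acid-mediated cleavage of all seven aryl methyl ethers with BBr3, which does not cleave the diaryl ether, dioxin or furan C–O bonds, should give the free heptaphenol.

**Compound list**

1 | 4-bromo-2,6-dimethoxybenzaldehyde | COc1cc(Br)cc(OC)c1C=O | starting material
2 | 3,5-dimethoxyphenol | COc1cc(O)cc(OC)c1 | starting material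
3 | 4-(3,5-dimethoxyphenoxy)-2,6-dimethoxybenzaldehyde | COc1cc(Oc2cc(OC)cc(OC)c2)cc(OC)c1C=O | intermediate
4 | 4-(3,5-dimethoxyphenoxy)-2-hydroxy-6-methoxybenzaldehyde | COc1cc(Oc2cc(OC)cc(OC)c2)cc(O)c1C=O | intermediate
5 | 2-bromo-1,3-difluorobenzene | Fc1cccc(F)c1Br | starting material
6 | 2-bromo-1,3-difluoro-4,6-diiodobenzene | Fc1c(I)cc(I)c(F)c1Br | intermediate
7 | chloromagnesium (3-bromo-2,4-difluoro-5-iodophenyl)(dimethylamino)methanolate | CN(C)C(O[Mg]Cl)c1cc(I)c(F)c(Br)c1F | intermediate (not isolated)
8 | bis(chloromagnesium) (5-bromo-4,6-difluoro-1,3-phenylene)bis[(dimethylamino)methanolate] | CN(C)C(O[Mg]Cl)c1cc(C(O[Mg]Cl)N(C)C)c(F)c(Br)c1F | intermediate (not isolated)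
9 | 5-bromo-4,6-difluorobenzene-1,3-dicarbaldehyde | O=Cc1cc(C=O)c(F)c(Br)c1F | intermediate
10 | 5-bromo-4-fluoro-6-[5-(3,5-dimethoxyphenoxy)-2-formyl-3-methoxyphenoxy]benzene-1,3-dicarbaldehyde | O=Cc1cc(C=O)c(Oc2cc(Oc3cc(OC)cc(OC)c3)cc(OC)c2C=O)c(Br)c1F | intermediate (not isolated)
11 | 5-bromo-4-(3,5-dimethoxyphenoxy)-6-[5-(3,5-dimethoxyphenoxy)-2-formyl-3-methoxyphenoxy]benzene-1,3-dicarbaldehyde | O=Cc1cc(C=O)c(Oc2cc(Oc3cc(OC)cc(OC)c3)cc(OC)c2C=O)c(Br)c1Oc1cc(OC)cc(OC)c1 | intermediate
12 | tris-formate of 13 (formate esters at both B-ring oxygens and at the D-ring 2-oxygen) | O=COc1cc(OC=O)c(Oc2cc(Oc3cc(OC)cc(OC)c3)cc(OC)c2OC=O)c(Br)c1Oc1cc(OC)cc(OC)c1 | intermediate (not isolated)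
13 | 5-bromo-4-(3,5-dimethoxyphenoxy)-6-[5-(3,5-dimethoxyphenoxy)-2-hydroxy-3-methoxyphenoxy]benzene-1,3-diol | Oc1cc(O)c(Oc2cc(Oc3cc(OC)cc(OC)c3)cc(OC)c2O)c(Br)c1Oc1cc(OC)cc(OC)c1 | intermediate
14 | 4,8-bis(3,5-dimethoxyphenoxy)-6-methoxydibenzo[b,e][1,4]dioxine-1,3-diol | COc1cc(Oc2cc(OC)cc(OC)c2)cc2Oc3c(O)cc(O)c(Oc4cc(OC)cc(OC)c4)c3Oc12 | intermediate (not isolated)
15 | 4,8-bis(3,5-dimethoxyphenoxy)-1,3,6-trimethoxydibenzo[b,e][1,4]dioxine | COc1cc(Oc2cc(OC)cc(OC)c2)cc2Oc3c(OC)cc(OC)c(Oc4cc(OC)cc(OC)c4)c3Oc12 | intermediate
16 | hepta-O-methyl ether of the target (furan closed between C9 and C2') | COc1cc(OC)cc(Oc2c(OC)cc(OC)c3c2Oc2c(OC)cc4oc5cc(OC)cc(OC)c5c4c2O3)c1 | intermediate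
17 | CNP0256302.0 (fucofuroeckol-type heptaphenol) | Oc1cc(O)cc(Oc2c(O)cc(O)c3c2Oc2c(O)cc4oc5cc(O)cc(O)c5c4c2O3)c1 | target

**Step count and risks**

Total step count: 9.
Longest linear sequence: 7 steps (steps 1, 2, 5, 6, 7, 8, 9 from compound 1; the branch from compound 5 through steps 3 and 4 is equally long).

The three steps most likely to fail:

Step 8 (key step). The second C–H palladation may occur at C7 instead of C9, or ring closure into the crowded bay region may not take place, so that the electron-rich rings are acetoxylated or homocoupled instead. Fallback (furan first, dioxin last): the route sets out from 3, in which ring D is still symmetric, so that the same Pd(OAc)2/PivOH/air cyclisation can give only one product, 1,3,7,9-tetramethoxydibenzo[b,d]furan-2-carbaldehyde F1. BCl3 (1 equiv) should then cleave the bay-region 1-methoxy group, which is twisted out of plane by the 9-methoxy group and is the more basic of the two chelating ortho-methoxy groups, to give 1-hydroxy-3,7,9-trimethoxydibenzo[b,d]furan-2-carbaldehyde F2. SNAr of F2 with 9 (K2CO3, DMF) should give the mono-aryl fluoro dialdehyde F3, and SNAr with 2 the tris-aldehyde F4. Baeyer–Villiger oxidation with mCPBA should give the tris-formate F5 and methanolysis the triphenol F6. Copper-catalysed Ullmann closure should give the pentacyclic B-ring diol F7, and methylation with MeI brings the route back at 16.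

Step 7. Oxidative addition at the electron-rich bromide flanked by two aryloxy groups may be slow in the presence of three phenoxides, which would lead to protodebromination, intermolecular etherification or oxidation of the polyphenoxide. Fallback (closure on a mono-phenol): the route sets out from 13. Exhaustive methylation (MeI, K2CO3, acetone) should give the tri-O-methyl bromide F8. BCl3 at low temperature should then cleave only the one methoxy group that is flanked by two oxygen substituents (the middle oxygen of the 1,2,3-trioxygenated array on ring D) to give the mono-phenol F9. Intramolecular Ullmann etherification of F9, which has no other acidic group, comes back to the route at 15.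

Step 5. The symmetric difluoride 9 may be arylated twice by 4, or the hydrogen-bonded ortho-formyl phenoxide of 4 may attack slowly, either of which wastes the more valuable fragment. Fallback (desymmetrise with the cheap partner first): the route sets out from 9, used in excess, with 2 as the limiting reagent (K2CO3, DMF, 0 °C), which should give 5-bromo-4-(3,5-dimethoxyphenoxy)-6-fluorobenzene-1,3-dicarbaldehyde F10. F10 is isolated and the excess 9 recovered. SNAr of F10 with 4 (K2CO3, DMF, 50 °C), now with a single C–F left, comes back to the route at 11.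

Further compounds
F1 | step 8 | 1,3,7,9-tetramethoxydibenzo[b,d]furan-2-carbaldehyde | COc1cc2oc3cc(OC)cc(OC)c3c2c(OC)c1C=O
F2 | step 8 | 1-hydroxy-3,7,9-trimethoxydibenzo[b,d]furan-2-carbaldehyde | COc1cc2oc3cc(OC)cc(OC)c3c2c(O)c1C=O
F3 | step 8 | 5-bromo-4-fluoro-6-[(2-formyl-3,7,9-trimethoxydibenzo[b,d]furan-1-yl)oxy]benzene-1,3-dicarbaldehyde | O=Cc1cc(C=O)c(Oc2c(C=O)c(OC)cc3oc4cc(OC)cc(OC)c4c23)c(Br)c1F
F4 | step 8 | 5-bromo-4-(3,5-dimethoxyphenoxy)-6-[(2-formyl-3,7,9-trimethoxydibenzo[b,d]furan-1-yl)oxy]benzene-1,3-dicarbaldehyde | O=Cc1cc(C=O)c(Oc2c(C=O)c(OC)cc3oc4cc(OC)cc(OC)c4c23)c(Br)c1Oc1cc(OC)cc(OC)c1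
F5 | step 8 | tris-formate of F6 (formate esters at both B-ring oxygens and at the dibenzofuran 2-oxygen) | O=COc1cc(OC=O)c(Oc2c(OC=O)c(OC)cc3oc4cc(OC)cc(OC)c4c23)c(Br)c1Oc1cc(OC)cc(OC)c1
F6 | step 8 | 5-bromo-4-(3,5-dimethoxyphenoxy)-6-[(2-hydroxy-3,7,9-trimethoxydibenzo[b,d]furan-1-yl)oxy]benzene-1,3-diol | Oc1cc(O)c(Oc2c(O)c(OC)cc3oc4cc(OC)cc(OC)c4c23)c(Br)c1Oc1cc(OC)cc(OC)c1
F7 | step 8 | penta-O-methyl ether of the target with free C1–OH and C3–OH on ring B | COc1cc(OC)cc(Oc2c(O)cc(O)c3c2Oc2c(OC)cc4oc5cc(OC)cc(OC)c5c4c2O3)c1
F8 | step 7 | 3-bromo-2-(3,5-dimethoxyphenoxy)-4-[5-(3,5-dimethoxyphenoxy)-2,3-dimethoxyphenoxy]-1,5-dimethoxybenzene | COc1cc(OC)c(Oc2cc(Oc3cc(OC)cc(OC)c3)cc(OC)c2OC)c(Br)c1Oc1cc(OC)cc(OC)c1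
F9 | step 7 | 2-[2-bromo-3-(3,5-dimethoxyphenoxy)-4,6-dimethoxyphenoxy]-4-(3,5-dimethoxyphenoxy)-6-methoxyphenol | COc1cc(OC)c(Oc2cc(Oc3cc(OC)cc(OC)c3)cc(OC)c2O)c(Br)c1Oc1cc(OC)cc(OC)c1
F10 | step 5 | 5-bromo-4-(3,5-dimethoxyphenoxy)-6-fluorobenzene-1,3-dicarbaldehyde | O=Cc1cc(C=O)c(F)c(Br)c1Oc1cc(OC)cc(OC)c1
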